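Each quinone ring (rings A and B; C1=O, C2–OH, C3–chain, C4=O, C5–OMe, C6–Me) is cut into an oxalyl unit (C1–C2) and a 2,3-dioxygenated butadiene (C3–C6). The key step is a double C-acylation of a bis(2-silyloxy-3-methoxy-1,3-diene) by two molecules of oxalyl chloride, one per ring. In one operation it forms C6–C1 and C2–C3 in both rings and delivers the hydroxyquinones at their final oxidation level; the silylated oxygen becomes the C4 carbonyl and the methylated one stays as the C5 methoxy group. The precursor is an acyclic C24 tetraene, assembled two-directionally by double conjugate addition of a C12 di-Grignard reagent to a small methoxy dienone. The twofold symmetry about the (CH2)14 tether is used throughout.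

Key step: step 4

Remark: the tether is read as fourteen CH2 groups between the two ring C3 atoms, and the target is written as its 2-hydroxy-1,4-benzoquinone tautomer. The enol-ether geometries given for 5, 8 and 10 are those expected; none is carried into the target, which has no stereocentre. In the two-directional steps each chain end consumes its own molecule of the partner: two of 5 and of Me3SiCl in step 3, two of 9 in step 4.

Step 1
Reactants: 1 allyl methyl ether (3-methoxyprop-1-ene)
Product: 2 (Z)-1-methoxyprop-1-ene
Conditions: KOtBu (0.2 equiv), DMSO, 20 → 60 °C, product distilled from the pot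
Reagents that add atoms: none
Why: base-mediated prototropic isomerisation of an allyl ether to the conjugated propenyl ether, in which the potassium-coordinated cisoid oxyallyl anion is reprotonated at the terminal carbon, so the cis (Z) enol ether is expected as the predominant kinetic product.

Step 2
Reactants: 2 (Z)-1-methoxyprop-1-ene; 3 N-methoxy-N-methylacrylamide
Product: 5 (4Z)-4-methoxyhexa-1,4-dien-3-one, via (Z)-(1-methoxyprop-1-en-1-yl)lithium 4 (not isolated)
Conditions: t-BuLi, THF/pentane, −78 → −10 °C; then 3, −78 °C; inverse quench into cold 0.5 M HCl/Et2O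
Reagents that add atoms: tert-butyllithium, [Li]C(C)(C)C (its lithium is held only in intermediate 4)
Why: oxygen-directed α-lithiation of the Z enol ether with retention of configuration, then acylation by a Weinreb amide, whose chelated tetrahedral intermediate should stop at the ketone and favour 1,2- over 1,4-attack; the acidic quench keeps the liberated amine protonated so that it cannot add to the vinyl ketone, and the Z geometry of the future C5=C6 bond comes from 2.

Step 3
Reactants: 5 (4Z)-4-methoxyhexa-1,4-dien-3-one; 6 1,12-dibromododecane
Product: 8 (2Z,4Z,20Z,22Z)-3,22-dimethoxy-4,21-bis(trimethylsilyloxy)tetracosa-2,4,20,22-tetraene, via dodecane-1,12-diylbis(magnesium bromide) 7 (not isolated)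
Conditions: 6, Mg, THF, 40 °C; then CuBr·SMe2 (10 mol%), Me3SiCl, HMPA, 5 (2.3 equiv), THF, −78 °C; Et3N/pentane work-up
Reagents that add atoms: chlorotrimethylsilane, C[Si](C)(C)Cl; magnesium, [Mg] (held only in intermediate 7)
Why: Me3SiCl-accelerated copper-catalysed conjugate addition of a Grignard reagent at both chain ends; only the unsubstituted vinyl terminus of 5 should be attacked, because the other alkene is β-methylated and made electron-rich by its α-methoxy group, and the enolate is silylated as it forms, which fixes the cross-conjugated dienol ether regiospecifically with the Z geometry expected from the s-cis enone.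

Step 4
Reactants: 8 (2Z,4Z,20Z,22Z)-3,22-dimethoxy-4,21-bis(trimethylsilyloxy)tetracosa-2,4,20,22-tetraene; 9 oxalyl chloride
Product: 11 3,3'-(tetradecane-1,14-diyl)bis(2-hydroxy-5-methoxy-6-methylcyclohexa-2,5-diene-1,4-dione), via bis(chlorooxalyl) tetraene 10 (not isolated)
Conditions: 9 (2.05 equiv, slow addition), 2,6-di-tert-butyl-4-methylpyridine (2.2 equiv), Me3SiOTf (0.2 equiv), CH2Cl2 (0.01 M), −78 → 20 °C; then 1 M HCl wash
Reagents that add atoms: oxalyl chloride, ClC(=O)C(=O)Cl (the second of the two molecules of 9 consumed per molecule of 8; each ring draws C1, C2 and both of their oxygen atoms from one molecule)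
Why: Proposed new method: two molecules of 9 are taken up, one per diene (8 + 2 (COCl)2 → 11 + 2 Me3SiCl + 2 HCl), each diene being C-acylated at one terminus (drawn for C6, the β-carbon of the methyl enol ether, with loss of HCl to the pyridine base), after which the pendant α-oxoacyl chloride acylates the other terminus C3 (the β-carbon of the silyl enol ether) with loss of Me3SiCl and the resulting 1,2,4-trione enolises to the 2-hydroxy-1,4-quinone; the reverse order of the two acylations converges on the same ring, so C6–C1 and C2–C3 are both made in the flask and every oxygen of 11 is accounted for (C1=O and C2–OH from oxalyl chloride, C4=O from the silyl ether, C5–OMe from the methyl ether). The closest known reaction types are the C-acylation of enol ethers and of silyl enol ethers by oxalyl chloride and the double Friedel–Crafts acylation of electron-rich 2,2'-biaryls by oxalyl chloride to phenanthrene-9,10-diones, of which this is the non-aromatic analogue. Each ring closes in a 6-(enolendo)-exo-trig mode, the nucleophilic enol-ether double bond lying inside the new six-membered ring and the acyl chloride carbonyl outside it. No stereocentre is formed, and the enol-ether geometries of 8 are erased. The step needs C- rather than O-acylation in the ring closure (the known five-membered O-closure of oxalylated silyl enol ethers to furan-2,3-diones is the competitor), and a six-membered carbocyclic closure that ends in a stable vinylogous acid, high dilution and the acid scavenger are relied on to secure it. The OH/OMe placement needs no selectivity, because the oxygen on C4 carries silicon and that on C5 carries methyl from the start.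

Compound list
1 | allyl methyl ether (3-methoxyprop-1-ene) | C=CCOC | starting material
2 | (Z)-1-methoxyprop-1-ene | C/C=C\OC | intermediate
3 | N-methoxy-N-methylacrylamide | C=CC(=O)N(C)OC | starting material
4 | (Z)-(1-methoxyprop-1-en-1-yl)lithium (not isolated) | C/C=C(\OC)[Li] | intermediate
5 | (4Z)-4-methoxyhexa-1,4-dien-3-one | C=CC(=O)/C(OC)=C/C | intermediate
6 | 1,12-dibromododecane | BrCCCCCCCCCCCCBr | starting material
7 | dodecane-1,12-diylbis(magnesium bromide) (not isolated) | Br[Mg]CCCCCCCCCCCC[Mg]Br | intermediate
8 | (2Z,4Z,20Z,22Z)-3,22-dimethoxy-4,21-bis(trimethylsilyloxy)tetracosa-2,4,20,22-tetraene | C/C=C(\OC)/C(O[Si](C)(C)C)=C/CCCCCCCCCCCCCC/C=C(O[Si](C)(C)C)/C(OC)=C/C | intermediate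
9 | oxalyl chloride | ClC(=O)C(=O)Cl | starting material
10 | bis(chlorooxalyl) tetraene, (3E,5Z,21Z,23E)-4,23-dimethoxy-3,24-dimethyl-2,25-dioxo-5,22-bis(trimethylsilyloxy)hexacosa-3,5,21,23-tetraenedioyl dichloride (not isolated; drawn with both chain ends at the stage after the first acylation, one molecule of 9 having reacted at each end) | ClC(=O)C(=O)/C(C)=C(OC)\C(O[Si](C)(C)C)=C\CCCCCCCCCCCCCC/C=C(O[Si](C)(C)C)/C(OC)=C(C)\C(=O)C(Cl)=O | intermediate
11 | 3,3'-(tetradecane-1,14-diyl)bis(2-hydroxy-5-methoxy-6-methylcyclohexa-2,5-diene-1,4-dione) | COC1=C(C)C(=O)C(O)=C(CCCCCCCCCCCCCCC2=C(O)C(=O)C(C)=C(OC)C2=O)C1=O | target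

Total step count: 4. Longest linear sequence: 4 steps (1 → 2 → 5 → 8 → 11).

Steps most likely to fail

Step 4 (Proposed new method). The ring closure may go through the enol oxygen instead of carbon, giving five-membered furan-2,3-dione-type lactones. The two chain ends may also be bridged by one oxalyl chloride molecule or oligomerise, and the product hydroxyl may be chlorinated by excess reagent. The fallback uses known chemistry, sets out from 8 and comes back at 11, and makes the same C6–C1 and C2–C3 bonds by a concerted cycloaddition. Heating 8 with vinylene carbonate (neat, excess, BHT, 160 °C, sealed tube; one molecule adds to each diene) should give the Diels–Alder bis(cyclic carbonate) cycloadduct 1,14-bis[5-methoxy-4-methyl-2-oxo-6-(trimethylsilyloxy)-3a,4,7,7a-tetrahydro-1,3-benzodioxol-7-yl]tetradecane F1 as a mixture of diastereomers; both terminal diene substituents of 8 point outward, as the cycloaddition requires. Dehydrogenation with DDQ (dioxane, 80 °C) and aqueous work-up should aromatise both rings and free the phenols, giving 1,14-bis(6-hydroxy-5-methoxy-4-methyl-2-oxo-1,3-benzodioxol-7-yl)tetradecane F2. Methanolysis of the aryl carbonates (K2CO3, MeOH, 20 °C) under air should release the benzene-1,2,4-triols, which autoxidise to 11. Aromatising before the basic step avoids β-elimination of the C2 oxygen.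

Step 3. One chain end of the di-Grignard reagent may be lost by protonation or Wurtz coupling, leaving mono-adducts. Unsilylated enolate may start Michael oligomerisation of the vinyl ketone, and the trimethylsilyl dienol ether may hydrolyse during isolation. The fallback sets out from 2 (as its lithio derivative 4) and comes back at 8; it replaces conjugate addition by enolisation of a preformed C24 skeleton. Commercial octadecanedioic acid (OC(=O)CCCCCCCCCCCCCCCCC(=O)O) is activated with 1,1'-carbonyldiimidazole (THF, 40 °C) to 1,18-di(1H-imidazol-1-yl)octadecane-1,18-dione F3. Treatment with MeNHOMe·HCl then gives N1,N18-dimethoxy-N1,N18-dimethyloctadecanediamide F4. Double addition of 4 (THF, −78 °C) should give (2Z,22Z)-3,22-dimethoxytetracosa-2,22-diene-4,21-dione F5. Kinetic deprotonation of the two α'-methylene groups with LiN(i-Pr)2 (THF/HMPA, −78 °C, the additive favouring the enolate with oxygen cis to the chain) should give dilithium (2Z,4Z,20Z,22Z)-3,22-dimethoxytetracosa-2,4,20,22-tetraene-4,21-diolate F6, which Me3SiCl silylates on oxygen to 8.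

Step 2. The alkenyllithium may attack the acrylamide in the 1,4-sense, metalation of 2 may occur at the allylic methyl instead of the vinylic position, and the volatile dienone may polymerise or take up liberated amine during work-up. The fallback sets out from 2 (through 4) and comes back at 5; it changes the acylation into an aldehyde addition followed by oxidation, so that no amine is ever present. 1,2-Addition of 4 to acrolein (THF, −78 °C) should give racemic (4Z)-4-methoxyhexa-1,4-dien-3-ol F7, and oxidation of this doubly allylic alcohol with MnO2 (CH2Cl2, 20 °C) should give 5.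

Further compounds
F1 | step 4 | 1,14-bis[5-methoxy-4-methyl-2-oxo-6-(trimethylsilyloxy)-3a,4,7,7a-tetrahydro-1,3-benzodioxol-7-yl]tetradecane (mixture of diastereomers, all stereocentres erased on aromatisation) | CC1C(OC)=C(O[Si](C)(C)C)C(CCCCCCCCCCCCCCC2C(O[Si](C)(C)C)=C(OC)C(C)C3OC(=O)OC23)C2OC(=O)OC12
F2 | step 4 | 1,14-bis(6-hydroxy-5-methoxy-4-methyl-2-oxo-1,3-benzodioxol-7-yl)tetradecane | Cc1c(OC)c(O)c(CCCCCCCCCCCCCCc2c(O)c(OC)c(C)c3OC(=O)Oc23)c2OC(=O)Oc12
F3 | step 3 | 1,18-di(1H-imidazol-1-yl)octadecane-1,18-dione | O=C(CCCCCCCCCCCCCCCCC(=O)n1ccnc1)n1ccnc1
F4 | step 3 | N1,N18-dimethoxy-N1,N18-dimethyloctadecanediamide | CON(C)C(=O)CCCCCCCCCCCCCCCCC(=O)N(C)OC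
F5 | step 3 | (2Z,22Z)-3,22-dimethoxytetracosa-2,22-diene-4,21-dione | C/C=C(\OC)C(=O)CCCCCCCCCCCCCCCCC(=O)/C(OC)=C/C
F6 | step 3 | dilithium (2Z,4Z,20Z,22Z)-3,22-dimethoxytetracosa-2,4,20,22-tetraene-4,21-diolate | C/C=C(\OC)/C(O[Li])=C/CCCCCCCCCCCCCC/C=C(O[Li])/C(OC)=C/C
F7 | step 2 | (4Z)-4-methoxyhexa-1,4-dien-3-ol (racemic) | C=CC(O)/C(OC)=C/C
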